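## Retrosynthetic overview

- The target comes from the O-silyl lactone by base equilibration of C3 to the trans arrangement with loss of the silyl group; C4 (R) is already fixed.
- The lactone ring, the only ring formed, is closed second to last from a 4-hydroxy ester made by chemoselective reduction of the imide carbonyl of a 2,3-dibenzylsuccinate imide/methyl ester.
- Key disconnection: the C3–C4 bond, alpha-carbon to alpha-carbon, by oxidative heterocoupling of an Evans imide enolate with an ester enolate. One alpha-carbon reacts as an oxidised, electrophilic (enolonium-type) partner.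
- The imide comes from 3-(3,4,5-trimethoxyphenyl)propanoic acid and (S)-4-benzyl-oxazolidin-2-one; the ester comes from methyl dihydroferulate and TBSCl.

Assumption: where both epimers at the carbon alpha to the ester or lactone carbonyl form and are carried on together, they share one number and the SMILES leaves that one centre open; it is fixed in step 5.

## Route

Step 1
Reactants: 1 3-(3,4,5-trimethoxyphenyl)propanoic acid; 2 (S)-4-benzyl-1,3-oxazolidin-2-one
Product: 4 (4S)-4-benzyl-3-[3-(3,4,5-trimethoxyphenyl)propanoyl]-1,3-oxazolidin-2-one, via mixed pivalic anhydride 3 (not isolated)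
Conditions: PivCl, Et3N, THF, −20 °C; then LiCl, 2, rt
Reagents that add atoms: none
Why: One-pot mixed-anhydride N-acylation, in which the LiCl/Et3N-activated oxazolidinone attacks the less hindered carbonyl of the pivalic anhydride; no stereocentre is touched.

Step 2
Reactants: 5 methyl 3-(4-hydroxy-3-methoxyphenyl)propanoate
Product: 6 methyl 3-[4-(tert-butyldimethylsilyloxy)-3-methoxyphenyl]propanoate
Conditions: TBSCl, imidazole, DMF, rt
Reagents that add atoms: tert-butyldimethylsilyl chloride (TBSCl), CC(C)(C)[Si](C)(C)Cl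
Why: Imidazole-promoted silylation of the phenol, so that no oxidisable phenoxide is present in step 3 and the group can fall off under methoxide in step 5.

Step 3
Reactants: 4 (4S)-4-benzyl-3-[3-(3,4,5-trimethoxyphenyl)propanoyl]-1,3-oxazolidin-2-one; 6 methyl 3-[4-(tert-butyldimethylsilyloxy)-3-methoxyphenyl]propanoate (1.2 equiv)
Product: 9 methyl (2RS,3R)-4-[(4S)-4-benzyl-2-oxo-1,3-oxazolidin-3-yl]-2-[4-(tert-butyldimethylsilyloxy)-3-methoxybenzyl]-4-oxo-3-(3,4,5-trimethoxybenzyl)butanoate (C2 epimer mixture), via lithium imide Z-enolate 7 (not isolated), via lithium ester enolate 8 (not isolated)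
Conditions: LiN(iPr)2 (2.3 equiv), THF, −78 °C; then Fe(acac)3 (2.2 equiv), −78 °C → rt
Reagents that add atoms: none
Why: Oxidative enolate heterocoupling, in which one-electron oxidation by Fe(acac)3 turns the more electron-rich ester enolate into an electrophilic alpha-carbonyl radical (an enolonium equivalent) that is captured by the chelated imide Z-enolate on the face away from the auxiliary benzyl group (the Evans alkylation sense), setting the future C4 as R; the different oxidation potentials of the two enolates favour cross-coupling over homocoupling, and the ester-side centre forms unselectively and is corrected in step 5.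

Step 4
Reactants: 9 methyl (2RS,3R)-4-[(4S)-4-benzyl-2-oxo-1,3-oxazolidin-3-yl]-2-[4-(tert-butyldimethylsilyloxy)-3-methoxybenzyl]-4-oxo-3-(3,4,5-trimethoxybenzyl)butanoate
Product: 11 (3RS,4R)-3-[4-(tert-butyldimethylsilyloxy)-3-methoxybenzyl]-4-(3,4,5-trimethoxybenzyl)oxolan-2-one (C3 epimer mixture), via hydroxy ester 10 (not isolated)
Conditions: LiBH4 (1.2 equiv), MeOH (1 equiv), THF, 0 °C; then TsOH (cat.), CH2Cl2, rt
Reagents that add atoms: none
Why: Reductive cleavage of the N-acyl oxazolidinone, whose activated exocyclic carbonyl is reduced by LiBH4 faster than the methyl ester, followed by lactonisation of the 4-hydroxy ester to the five-membered ring; C4 is not touched.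

Step 5
Reactants: 11 (3RS,4R)-3-[4-(tert-butyldimethylsilyloxy)-3-methoxybenzyl]-4-(3,4,5-trimethoxybenzyl)oxolan-2-one
Product: 13 (3R,4R)-3-(4-hydroxy-3-methoxybenzyl)-4-(3,4,5-trimethoxybenzyl)oxolan-2-one (target), via sodium phenoxide lactone 12 (not isolated)
Conditions: NaOMe (3 equiv), MeOH, 50 °C, under Ar; then 1 M HCl, rt
Reagents that add atoms: none
Why: Methoxide cleaves the aryl silyl ether and, through the lactone enolate, equilibrates C3 to the more stable trans (3R,4R) arrangement (base-mediated thermodynamic epimerisation, C4 not being acidic), and the acid quench frees the phenol and re-closes any methanolysed lactone.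

## Compound list

1 | 3-(3,4,5-trimethoxyphenyl)propanoic acid | COc1cc(CCC(=O)O)cc(OC)c1OC | starting material
2 | (S)-4-benzyl-1,3-oxazolidin-2-one | O=C1N[C@@H](Cc2ccccc2)CO1 | starting material
3 | 2,2-dimethylpropanoic 3-(3,4,5-trimethoxyphenyl)propanoic anhydride (mixed pivalic anhydride) | COc1cc(CCC(=O)OC(=O)C(C)(C)C)cc(OC)c1OC | intermediate
4 | (4S)-4-benzyl-3-[3-(3,4,5-trimethoxyphenyl)propanoyl]-1,3-oxazolidin-2-one | COc1cc(CCC(=O)N2[C@@H](Cc3ccccc3)COC2=O)cc(OC)c1OC | intermediate
5 | methyl 3-(4-hydroxy-3-methoxyphenyl)propanoate (methyl dihydroferulate) | COC(=O)CCc1ccc(O)c(OC)c1 | starting material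
6 | methyl 3-[4-(tert-butyldimethylsilyloxy)-3-methoxyphenyl]propanoate | COC(=O)CCc1ccc(O[Si](C)(C)C(C)(C)C)c(OC)c1 | intermediate
7 | lithium Z-enolate of imide 4 | COc1cc(C/C=C(\O[Li])N2[C@@H](Cc3ccccc3)COC2=O)cc(OC)c1OC | intermediate
8 | lithium enolate of ester 6 | [Li]O/C(OC)=C/Cc1ccc(O[Si](C)(C)C(C)(C)C)c(OC)c1 | intermediate
9 | methyl (2RS,3R)-4-[(4S)-4-benzyl-2-oxo-1,3-oxazolidin-3-yl]-2-[4-(tert-butyldimethylsilyloxy)-3-methoxybenzyl]-4-oxo-3-(3,4,5-trimethoxybenzyl)butanoate, C2 epimer mixture | COC(=O)C(Cc1ccc(O[Si](C)(C)C(C)(C)C)c(OC)c1)[C@@H](Cc1cc(OC)c(OC)c(OC)c1)C(=O)N1[C@@H](Cc2ccccc2)COC1=O | intermediate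
10 | methyl (2RS,3R)-2-[4-(tert-butyldimethylsilyloxy)-3-methoxybenzyl]-4-hydroxy-3-(3,4,5-trimethoxybenzyl)butanoate, C2 epimer mixture | COC(=O)C(Cc1ccc(O[Si](C)(C)C(C)(C)C)c(OC)c1)[C@@H](Cc1cc(OC)c(OC)c(OC)c1)CO | intermediate
11 | (3RS,4R)-3-[4-(tert-butyldimethylsilyloxy)-3-methoxybenzyl]-4-(3,4,5-trimethoxybenzyl)oxolan-2-one, C3 epimer mixture | COc1cc(CC2C(=O)OC[C@@H]2Cc2cc(OC)c(OC)c(OC)c2)ccc1O[Si](C)(C)C(C)(C)C | intermediate
12 | sodium 2-methoxy-4-{[(4R)-2-oxo-4-(3,4,5-trimethoxybenzyl)oxolan-3-yl]methyl}phenolate, C3 epimers equilibrating | COc1cc(CC2C(=O)OC[C@@H]2Cc2cc(OC)c(OC)c(OC)c2)ccc1[O-].[Na+] | intermediate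
13 | (3R,4R)-3-(4-hydroxy-3-methoxybenzyl)-4-(3,4,5-trimethoxybenzyl)oxolan-2-one | COc1cc(C[C@H]2C(=O)OC[C@@H]2Cc2cc(OC)c(OC)c(OC)c2)ccc1O | target

## Step count

Total step count: 5.
Longest linear sequence: 4 steps (1 → 4 → 9 → 11 → 13, or 5 → 6 → 9 → 11 → 13).

## Steps most likely to fail

**Step 3 (oxidative heterocoupling).** The risks are homodimers, low conversion and weaker face control than in a two-electron alkylation. The fallback makes the same bond with a two-electron electrophilic alpha-carbon and brings in the second benzyl group afterwards. It sets out from 4 and comes back at 13.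
- NaN(SiMe3)2 in THF at −78 °C gives the sodium Z-enolate of imide 4 F1.
- Alkylation with tert-butyl bromoacetate on the face away from the auxiliary benzyl group gives tert-butyl (3R)-4-[(4S)-4-benzyl-2-oxo-1,3-oxazolidin-3-yl]-4-oxo-3-(3,4,5-trimethoxybenzyl)butanoate F2.
- LiBH4/MeOH in THF at 0 °C gives tert-butyl (3R)-4-hydroxy-3-(3,4,5-trimethoxybenzyl)butanoate F3.
- TsOH in warm toluene closes this to (4R)-4-(3,4,5-trimethoxybenzyl)oxolan-2-one F4.
- LiN(iPr)2 in THF at −78 °C gives the lithium enolate of this lactone F5.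
- Commercial 4-benzyloxy-3-methoxybenzyl bromide alkylates it anti to the C4 substituent, giving (3R,4R)-3-(4-benzyloxy-3-methoxybenzyl)-4-(3,4,5-trimethoxybenzyl)oxolan-2-one F6.
- Hydrogenolysis (H2, zerovalent palladium on carbon, Pd/C, EtOAc) gives 13.

**Step 4 (chemoselective imide reduction).** The risks are over-reduction of the methyl ester or lactone to the diol, and ring-opening of the hindered imide at the oxazolidinone carbonyl. The fallback replaces hydride cleavage by hydrolytic cleavage and a carboxylic-acid-selective reduction. It sets out from 9 and comes back at 11.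
- LiOH/H2O2 in THF/H2O at 0 °C, kept short, removes the auxiliary at the exocyclic carbonyl and gives (2R,3RS)-3-[4-(tert-butyldimethylsilyloxy)-3-methoxybenzyl]-4-methoxy-4-oxo-2-(3,4,5-trimethoxybenzyl)butanoic acid F7.
- BH3·SMe2 in THF at 0 °C reduces only the free acid, giving hydroxy ester 10.
- Catalytic TsOH closes 10 to 11.

**Step 5 (one-pot epimerisation and desilylation).** The risks are partial methanolysis of the lactone, so that acyclic material re-closes without trans control, and incomplete equilibration. The fallback separates the two events and avoids any nucleophilic base. It sets out from 11 and comes back at 13.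
- DBU in toluene at 80 °C equilibrates the intact lactone to (3R,4R)-3-[4-(tert-butyldimethylsilyloxy)-3-methoxybenzyl]-4-(3,4,5-trimethoxybenzyl)oxolan-2-one F8, purified as the single trans isomer.
- Bu4NF buffered with AcOH in THF at 0 °C removes the silyl group and gives 13.

## Further compounds

F1 | step 3 | sodium Z-enolate of imide 4 | COc1cc(C/C=C(\O[Na])N2[C@@H](Cc3ccccc3)COC2=O)cc(OC)c1OC
F2 | step 3 | tert-butyl (3R)-4-[(4S)-4-benzyl-2-oxo-1,3-oxazolidin-3-yl]-4-oxo-3-(3,4,5-trimethoxybenzyl)butanoate | CC(C)(C)OC(=O)C[C@@H](Cc1cc(OC)c(OC)c(OC)c1)C(=O)N1[C@@H](Cc2ccccc2)COC1=O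
F3 | step 3 | tert-butyl (3R)-4-hydroxy-3-(3,4,5-trimethoxybenzyl)butanoate | CC(C)(C)OC(=O)C[C@@H](Cc1cc(OC)c(OC)c(OC)c1)CO
F4 | step 3 | (4R)-4-(3,4,5-trimethoxybenzyl)oxolan-2-one | COc1cc(C[C@H]2COC(=O)C2)cc(OC)c1OC
F5 | step 3 | lithium enolate of lactone F4 | COc1cc(C[C@H]2COC(O[Li])=C2)cc(OC)c1OC
F6 | step 3 | (3R,4R)-3-(4-benzyloxy-3-methoxybenzyl)-4-(3,4,5-trimethoxybenzyl)oxolan-2-one | COc1cc(C[C@H]2C(=O)OC[C@@H]2Cc2cc(OC)c(OC)c(OC)c2)ccc1OCc1ccccc1
F7 | step 4 | (2R,3RS)-3-[4-(tert-butyldimethylsilyloxy)-3-methoxybenzyl]-4-methoxy-4-oxo-2-(3,4,5-trimethoxybenzyl)butanoic acid | COC(=O)C(Cc1ccc(O[Si](C)(C)C(C)(C)C)c(OC)c1)[C@@H](Cc1cc(OC)c(OC)c(OC)c1)C(=O)O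
F8 | step 5 | (3R,4R)-3-[4-(tert-butyldimethylsilyloxy)-3-methoxybenzyl]-4-(3,4,5-trimethoxybenzyl)oxolan-2-one | COc1cc(C[C@H]2C(=O)OC[C@@H]2Cc2cc(OC)c(OC)c(OC)c2)ccc1O[Si](C)(C)C(C)(C)C
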